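## Retrosynthetic overview

1. The (E)-β-methoxy enone is made last from a methyl ketone (formylation, O-methylation). The methyl ketone comes from the ring-A aldehyde by methyl addition and oxidation; the same methyl addition turns a ring-B ketone into the ring-B tertiary carbinol.
2. Ring B comes from an amine-catalysed Michael/aldol (ketol-arrested Robinson) annulation of a ring-A diosphenol with (E)-pent-3-en-2-one. This forms two C–C bonds, the angular hydroxyl and three stereocentres.
3. The diosphenol comes from an α-hydroxy ketone (Riley oxidation), itself from a silyl enol ether (Rubottom oxidation). The sec-butyl group comes from a butenyl group by asymmetric hydrogenation.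
4. Ring A comes from an enantioselective Diels–Alder reaction of an achiral 2-silyloxy triene with methacrolein under a metal-free chiral oxazaborolidinium catalyst. This sets the first stereocentres, including the quaternary carbon.
5. Ring order: ring A (cycloaddition), then ring B (annulation). The triene comes from tiglic aldehyde and an acyl ylide.

Labels used below (not IUPAC locants): C3 = sec-butyl CH; ring A = C4(sec-butyl)–C5(CH3, acyl carbon C14)–C6–C11(OH)–C12(=O)–C13(OH, CH3); ring B = C6–C7(CH3)–C8–C9(OH, CH3)–C10–C11; β = the face of the ring-fusion hydrogen on C6, α = the opposite face.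

Assumption: the sense of induction of the three chiral catalysts (steps 3, 5 and 7) follows their usual models; each exists in both (pseudo)enantiomeric forms, and the antipode is used if the first run shows the opposite sense.

## Route

Step 1
Reactants: 1 (2E)-2-methylbut-2-enal (tiglic aldehyde); 2 3-(triphenyl-λ5-phosphanylidene)butan-2-one
Product: 3 (3E,5E)-3,5-dimethylhepta-3,5-dien-2-one
Conditions: toluene, 100 °C, 24 h
Reagents that add atoms: none
Why: Wittig olefination with a stabilised acyl ylide gives the (E)-trisubstituted enone and leaves the tiglyl double bond untouched; no stereocentre is formed.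

Step 2
Reactants: 3 (3E,5E)-3,5-dimethylhepta-3,5-dien-2-one
Product: 4 (3E,5E)-3,5-dimethyl-2-[(triisopropylsilyl)oxy]hepta-1,3,5-triene
Conditions: TIPSOTf (1.2 equiv), Et3N (1.5 equiv), CH2Cl2, 0 °C
Reagents that add atoms: triisopropylsilyl trifluoromethanesulfonate, CC(C)[Si](C(C)C)(C(C)C)OS(=O)(=O)C(F)(F)F
Why: Soft enolisation (silyl enol ether formation) takes place at the acetyl CH3, the only α-position bearing hydrogen, and gives the 2-silyloxy diene needed for the cycloaddition; no stereocentre is formed.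

Step 3
Reactants: 4 (3E,5E)-3,5-dimethyl-2-[(triisopropylsilyl)oxy]hepta-1,3,5-triene; 5 2-methylprop-2-enal (methacrolein)
Product: 6 (1R,2S)-2-[(2E)-but-2-en-2-yl]-1,3-dimethyl-4-[(triisopropylsilyl)oxy]cyclohex-3-ene-1-carbaldehyde
Conditions: triflimide salt of the (R)-α,α-diphenylprolinol-derived B-(o-tolyl)oxazaborolidine (20 mol%, from the oxazaborolidine and Tf2NH), CH2Cl2, −78 → −40 °C
Reagents that add atoms: none
Why: Enantioselective Diels–Alder reaction under metal-free chiral boron Lewis acid catalysis: the CH2 terminus next to C–OSi bonds to the enal β-carbon and C4 to the α-carbon ("para/ortho" product), the formyl group sits endo so that CHO and butenyl end up cis, and the catalyst-bound s-trans enal is open on one face only, which fixes C4 and the quaternary C5.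

Step 4
Reactants: 6 (1R,2S)-2-[(2E)-but-2-en-2-yl]-1,3-dimethyl-4-[(triisopropylsilyl)oxy]cyclohex-3-ene-1-carbaldehyde
Product: 8 (1R,2R,3S)-2-[(2E)-but-2-en-2-yl]-3-hydroxy-1,3-dimethyl-4-oxocyclohexane-1-carbaldehyde, via silyloxy epoxide 7 (not isolated)
Conditions: DMDO (1.05 equiv) in acetone, CH2Cl2, −78 °C; then TBAF, AcOH, THF, 0 °C
Reagents that add atoms: dimethyldioxirane, CC1(C)OO1
Why: Rubottom oxidation: the tetrasubstituted silyl enol ether is far more electron-rich than the trisubstituted butenyl alkene and is epoxidised first, anti to the adjacent pseudo-axial butenyl group, so that fluoride-induced opening gives the C12 ketone with the tertiary C13–OH trans to the butenyl group.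

Step 5
Reactants: 8 (1R,2R,3S)-2-[(2E)-but-2-en-2-yl]-3-hydroxy-1,3-dimethyl-4-oxocyclohexane-1-carbaldehyde
Product: 9 (1R,2R,3S)-2-[(2S)-butan-2-yl]-3-hydroxy-1,3-dimethyl-4-oxocyclohexane-1-carbaldehyde
Conditions: H2 (50 bar), [Ir(cod)(L)]BArF (2 mol%; L = (S)-7-(di-tert-butylphosphinooxy)-2-phenyl-6,7-dihydro-5H-cyclopenta[b]pyridine), CH2Cl2, 25 °C
Reagents that add atoms: none
Why: Asymmetric hydrogenation of an unfunctionalised trisubstituted alkene with a cationic monovalent iridium N,P-ligand catalyst (Crabtree-type) sets C3 by catalyst control, the (E)-2-cycloalkylbut-2-ene motif being a favourable substrate class, while ketone, aldehyde and tertiary alcohol stay intact.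

Step 6
Reactants: 9 (1R,2R,3S)-2-[(2S)-butan-2-yl]-3-hydroxy-1,3-dimethyl-4-oxocyclohexane-1-carbaldehyde
Product: 10 (1R,5S,6R)-6-[(2S)-butan-2-yl]-3,5-dihydroxy-1,5-dimethyl-4-oxocyclohex-2-ene-1-carbaldehyde
Conditions: SeO2 (1.3 equiv), 1,4-dioxane/H2O (20:1), 90 °C
Reagents that add atoms: selenium dioxide, O=[Se]=O
Why: Riley oxidation converts the only enolisable α-methylene (C11; C13 is quaternary and the aldehyde has no α-hydrogen) into a carbonyl, and the 1,2-dione rests as the diosphenol enolised towards C6; no stereocentre is formed.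

Step 7
Reactants: 10 (1R,5S,6R)-6-[(2S)-butan-2-yl]-3,5-dihydroxy-1,5-dimethyl-4-oxocyclohex-2-ene-1-carbaldehyde; 11 (3E)-pent-3-en-2-one
Product: 13 (1S,2R,3S,4aR,8R,8aR)-2-[(2S)-butan-2-yl]-3,4a-dihydroxy-1,3,8-trimethyl-4,6-dioxodecahydronaphthalene-1-carbaldehyde, via Michael adduct 12 (not isolated)
Conditions: 9-amino-9-deoxy-epi-quinine (20 mol%), 2-fluorobenzoic acid (40 mol%), 11 (3 equiv), toluene, 25 °C, 48 h
Reagents that add atoms: none
Why: Proposed new method: a primary-amine iminium–enamine cascade that stops at the ketol (ketol-arrested Robinson annulation) on an α'-quaternary cyclic 1,2-dione — the quinuclidine deprotonates the diosphenol, C6 adds to the β-carbon of the iminium ion of 11 on the face left open by the catalyst (sets C7), the enamine shifts to the methyl terminus C10 and adds to the C11 carbonyl of the keto tautomer from the equatorial β side because the axial side is blocked by the syn-axial C5-methyl and C13-OH, while the C6 side chain stays equatorial to avoid the axial sec-butyl group, giving the trans-fused ketol with axial C11-OH and equatorial C7-methyl; the closest known chemistry is the amine-catalysed Michael/aldol reaction of cyclic 1,2-diones with enals (which ends in bridged bicycles) and the primary-amine-catalysed Robinson annulation of 1,3-dicarbonyl compounds with enones, neither shown for a fused ketol from a diosphenol.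

Step 8
Reactants: 13 (1S,2R,3S,4aR,8R,8aR)-2-[(2S)-butan-2-yl]-3,4a-dihydroxy-1,3,8-trimethyl-4,6-dioxodecahydronaphthalene-1-carbaldehyde
Product: 14 (2S,3R,4S,4aR,5R,7R,8aR)-3-[(2S)-butan-2-yl]-2,7,8a-trihydroxy-4-[(1RS)-1-hydroxyethyl]-2,4,5,7-tetramethyl-3,4,4a,5,6,7,8,8a-octahydronaphthalen-1(2H)-one
Conditions: CeCl3 (6 equiv), MeMgBr (6 equiv), THF, −78 → −40 °C; aq. NH4Cl
Reagents that add atoms: methylmagnesium bromide, C[Mg]Br
Why: Organocerium 1,2-addition, chosen because its low basicity suppresses retro-aldol cleavage and enolisation of the ketol: methyl adds to the C9 ketone from the equatorial β face (the axial path is blocked by the syn-axial C11 oxygen) to give the axial tertiary alcohol, and adds to the aldehyde to give a carbinol whose configuration is irrelevant, while the C12 ketone, flanked by two fully substituted carbons, does not react.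

Step 9
Reactants: 14 (2S,3R,4S,4aR,5R,7R,8aR)-3-[(2S)-butan-2-yl]-2,7,8a-trihydroxy-4-[(1RS)-1-hydroxyethyl]-2,4,5,7-tetramethyl-3,4,4a,5,6,7,8,8a-octahydronaphthalen-1(2H)-one
Product: 15 (2S,3R,4S,4aR,5R,7R,8aR)-4-acetyl-3-[(2S)-butan-2-yl]-2,7,8a-trihydroxy-2,4,5,7-tetramethyl-3,4,4a,5,6,7,8,8a-octahydronaphthalen-1(2H)-one
Conditions: Dess–Martin periodinane (1.5 equiv), pyridine, CH2Cl2, 0 → 25 °C
Reagents that add atoms: none
Why: Dess–Martin oxidation acts only on the single secondary alcohol (the three tertiary alcohols cannot be oxidised) and converges both carbinol epimers to the methyl ketone; no stereocentre of the core is touched.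

Step 10
Reactants: 15 (2S,3R,4S,4aR,5R,7R,8aR)-4-acetyl-3-[(2S)-butan-2-yl]-2,7,8a-trihydroxy-2,4,5,7-tetramethyl-3,4,4a,5,6,7,8,8a-octahydronaphthalen-1(2H)-one
Product: 17 (2S,3R,4S,4aR,5R,7R,8aR)-3-[(2S)-butan-2-yl]-2,7,8a-trihydroxy-4-[(2E)-3-methoxyprop-2-enoyl]-2,4,5,7-tetramethyl-3,4,4a,5,6,7,8,8a-octahydronaphthalen-1(2H)-one (CNP0304150.3), via hydroxymethylene ketone 16 (not isolated)
Conditions: LiN(SiMe3)2 (5 equiv), THF, −78 °C; CF3CH2OCHO (1.5 equiv), −78 → −20 °C; AcOH; then TMSCHN2 (excess), MeOH/toluene, 0 → 25 °C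
Reagents that add atoms: 2,2,2-trifluoroethyl formate, O=COCC(F)(F)F; (trimethylsilyl)diazomethane, C[Si](C)(C)C=[N+]=[N-]
Why: Claisen formylation of the only enolisable ketone (the acetyl CH3; C12 has no α-hydrogen) followed by O-methylation of the acidic hydroxymethylene enol with diazomethane formed in the flask, which leaves the tertiary alcohols untouched; the push–pull enol ether settles as the favoured (E)-isomer.

## Compound list

1 | (2E)-2-methylbut-2-enal (tiglic aldehyde) | C/C=C(\C)C=O | starting material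
2 | 3-(triphenyl-λ5-phosphanylidene)butan-2-one | CC(=O)C(C)=P(c1ccccc1)(c1ccccc1)c1ccccc1 | starting material
3 | (3E,5E)-3,5-dimethylhepta-3,5-dien-2-one | C/C=C(\C)/C=C(\C)C(C)=O | intermediate
4 | (3E,5E)-3,5-dimethyl-2-[(triisopropylsilyl)oxy]hepta-1,3,5-triene | C/C=C(\C)/C=C(\C)C(=C)O[Si](C(C)C)(C(C)C)C(C)C | intermediate
5 | 2-methylprop-2-enal (methacrolein) | CC(=C)C=O | starting material
6 | (1R,2S)-2-[(2E)-but-2-en-2-yl]-1,3-dimethyl-4-[(triisopropylsilyl)oxy]cyclohex-3-ene-1-carbaldehyde | C/C=C(\C)[C@@H]1[C@](C)(C=O)CCC(O[Si](C(C)C)(C(C)C)C(C)C)=C1C | intermediate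
7 | silyloxy epoxide of 6 (C3=C4 of 6 epoxidised on the face opposite the butenyl group; 7-oxabicyclo[4.1.0]heptane core) | C/C=C(\C)[C@@H]1[C@](C)(C=O)CC[C@@]2(O[Si](C(C)C)(C(C)C)C(C)C)O[C@@]12C | intermediate (not isolated)
8 | (1R,2R,3S)-2-[(2E)-but-2-en-2-yl]-3-hydroxy-1,3-dimethyl-4-oxocyclohexane-1-carbaldehyde | C/C=C(\C)[C@@H]1[C@](C)(C=O)CCC(=O)[C@@]1(C)O | intermediate
9 | (1R,2R,3S)-2-[(2S)-butan-2-yl]-3-hydroxy-1,3-dimethyl-4-oxocyclohexane-1-carbaldehyde | CC[C@H](C)[C@@H]1[C@](C)(C=O)CCC(=O)[C@@]1(C)O | intermediate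
10 | (1R,5S,6R)-6-[(2S)-butan-2-yl]-3,5-dihydroxy-1,5-dimethyl-4-oxocyclohex-2-ene-1-carbaldehyde | CC[C@H](C)[C@@H]1[C@](C)(C=O)C=C(O)C(=O)[C@@]1(C)O | intermediate
11 | (3E)-pent-3-en-2-one | C/C=C/C(C)=O | starting material
12 | (1S,5S,6R)-6-[(2S)-butan-2-yl]-3,5-dihydroxy-1,5-dimethyl-4-oxo-2-[(2R)-4-oxopentan-2-yl]cyclohex-2-ene-1-carbaldehyde (Michael adduct, diosphenol tautomer) | CC[C@H](C)[C@@H]1[C@](C)(C=O)C([C@H](C)CC(C)=O)=C(O)C(=O)[C@@]1(C)O | intermediate (not isolated)
13 | (1S,2R,3S,4aR,8R,8aR)-2-[(2S)-butan-2-yl]-3,4a-dihydroxy-1,3,8-trimethyl-4,6-dioxodecahydronaphthalene-1-carbaldehyde | CC[C@H](C)[C@@H]1[C@](C)(C=O)[C@H]2[C@H](C)CC(=O)C[C@]2(O)C(=O)[C@@]1(C)O | intermediate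
14 | (2S,3R,4S,4aR,5R,7R,8aR)-3-[(2S)-butan-2-yl]-2,7,8a-trihydroxy-4-[(1RS)-1-hydroxyethyl]-2,4,5,7-tetramethyl-3,4,4a,5,6,7,8,8a-octahydronaphthalen-1(2H)-one | CC[C@H](C)[C@@H]1[C@](C)(C(C)O)[C@H]2[C@H](C)C[C@@](C)(O)C[C@]2(O)C(=O)[C@@]1(C)O | intermediate
15 | (2S,3R,4S,4aR,5R,7R,8aR)-4-acetyl-3-[(2S)-butan-2-yl]-2,7,8a-trihydroxy-2,4,5,7-tetramethyl-3,4,4a,5,6,7,8,8a-octahydronaphthalen-1(2H)-one | CC[C@H](C)[C@@H]1[C@](C)(C(C)=O)[C@H]2[C@H](C)C[C@@](C)(O)C[C@]2(O)C(=O)[C@@]1(C)O | intermediate
16 | (2S,3R,4S,4aR,5R,7R,8aR)-3-[(2S)-butan-2-yl]-2,7,8a-trihydroxy-4-[(2Z)-3-hydroxyprop-2-enoyl]-2,4,5,7-tetramethyl-3,4,4a,5,6,7,8,8a-octahydronaphthalen-1(2H)-one | CC[C@H](C)[C@@H]1[C@](C)(C(=O)/C=C\O)[C@H]2[C@H](C)C[C@@](C)(O)C[C@]2(O)C(=O)[C@@]1(C)O | intermediate (not isolated)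
17 | (2S,3R,4S,4aR,5R,7R,8aR)-3-[(2S)-butan-2-yl]-2,7,8a-trihydroxy-4-[(2E)-3-methoxyprop-2-enoyl]-2,4,5,7-tetramethyl-3,4,4a,5,6,7,8,8a-octahydronaphthalen-1(2H)-one (CNP0304150.3) | CC[C@H](C)[C@@H]1[C@](C)(C(=O)/C=C/OC)[C@H]2[C@H](C)C[C@@](C)(O)C[C@]2(O)C(=O)[C@@]1(C)O | target

## Step count and risks

Total step count: 10. Longest linear sequence: 10 (from 1 or 2 to 17).

The three steps most likely to fail:

**Step 7 (the proposed new annulation).** The C6–C7 bond is made next to the quaternary C5, so the cascade may be slow, give the wrong C7 sense, or dehydrate. The fallback uses known chemistry, sets out from 10 and returns at 13. The one-pot catalytic cascade is replaced by the classical two-stage, substrate-controlled Robinson ketol synthesis. Diosphenol 10 and enone 11 are combined with DBU (0.3 equiv) in MeCN; the anionic dione enolate is a stronger nucleophile than the neutral enol of the cascade. The Michael adduct 12 is isolated together with its C7 epimer, (1S,5S,6R)-6-[(2S)-butan-2-yl]-3,5-dihydroxy-1,5-dimethyl-4-oxo-2-[(2S)-4-oxopentan-2-yl]cyclohex-2-ene-1-carbaldehyde F1. F1 is separated and returned to the base treatment, where it re-equilibrates by retro-Michael/Michael. Purified 12 is then closed in a separate operation with stoichiometric pyrrolidine/AcOH in CH2Cl2 (enamine aldol, stopped at the ketol) to give 13.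

**Step 5 (C3 by asymmetric hydrogenation).** The hindered alkene may react slowly, isomerise, or give poor selectivity. The fallback sets out from 1 and returns at 9, and places C3 before the cycloaddition. Aldehyde 1 is reduced (NaBH4, CeCl3·7H2O, MeOH) to (2E)-2-methylbut-2-en-1-ol F2. F2 is hydrogenated with Ru(OAc)2[(S)-BINAP] and H2 in MeOH to (2S)-2-methylbutan-1-ol F3. F3 is oxidised (TEMPO, PhI(OAc)2, CH2Cl2) to (2S)-2-methylbutanal F4, which is not isolated; ylide 2 is added to the same solution to give (3E,5S)-3,5-dimethylhept-3-en-2-one F5. Silylation as in step 2 gives (3E,5S)-3,5-dimethyl-2-[(triisopropylsilyl)oxy]hepta-1,3-diene F6. Cycloaddition with 5 under the catalyst of step 3 gives (1R,2S)-2-[(2S)-butan-2-yl]-1,3-dimethyl-4-[(triisopropylsilyl)oxy]cyclohex-3-ene-1-carbaldehyde F7. DMDO epoxidation to the silyloxy epoxide of F7 F8 and treatment with TBAF/AcOH then give 9 directly.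

**Step 8 (double methyl addition).** The free ketol may undergo retro-aldol cleavage, or the C9 face selectivity may be eroded by the C11 alkoxide. The fallback sets out from 13 and returns at 14. The syn-diaxial C11 and C13 hydroxyls are tied up with tBu2Si(OTf)2 and 2,6-lutidine as the cyclic di-tert-butylsilylene of 13 F9. This removes the aldolate and makes the α face of C9 purely sterically blocked. MeMgBr/CeCl3 as in step 8 then gives the silylene-protected bis-carbinol F10, and HF·pyridine in THF releases 14.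

## Further compounds

F1 | step 7 | (1S,5S,6R)-6-[(2S)-butan-2-yl]-3,5-dihydroxy-1,5-dimethyl-4-oxo-2-[(2S)-4-oxopentan-2-yl]cyclohex-2-ene-1-carbaldehyde (C7 epimer of 12) | CC[C@H](C)[C@@H]1[C@](C)(C=O)C([C@@H](C)CC(C)=O)=C(O)C(=O)[C@@]1(C)O
F2 | step 5 | (2E)-2-methylbut-2-en-1-ol | C/C=C(\C)CO
F3 | step 5 | (2S)-2-methylbutan-1-ol | CC[C@H](C)CO
F4 | step 5 | (2S)-2-methylbutanal | CC[C@H](C)C=O
F5 | step 5 | (3E,5S)-3,5-dimethylhept-3-en-2-one | CC[C@H](C)/C=C(\C)C(C)=O
F6 | step 5 | (3E,5S)-3,5-dimethyl-2-[(triisopropylsilyl)oxy]hepta-1,3-diene | CC[C@H](C)/C=C(\C)C(=C)O[Si](C(C)C)(C(C)C)C(C)C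
F7 | step 5 | (1R,2S)-2-[(2S)-butan-2-yl]-1,3-dimethyl-4-[(triisopropylsilyl)oxy]cyclohex-3-ene-1-carbaldehyde | CC[C@H](C)[C@@H]1[C@](C)(C=O)CCC(O[Si](C(C)C)(C(C)C)C(C)C)=C1C
F8 | step 5 | silyloxy epoxide of F7 (epoxide on the face opposite the sec-butyl group) | CC[C@H](C)[C@@H]1[C@](C)(C=O)CC[C@@]2(O[Si](C(C)C)(C(C)C)C(C)C)O[C@@]12C
F9 | step 8 | cyclic di-tert-butylsilylene of 13 (silicon bridging the C11 and C13 oxygens) | CC[C@H](C)[C@@H]1[C@](C)(C=O)[C@H]2[C@H](C)CC(=O)C[C@]2(O[Si]3(C(C)(C)C)C(C)(C)C)C(=O)[C@@]1(C)O3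
F10 | step 8 | cyclic di-tert-butylsilylene of 14 (C9 tertiary carbinol and 1-hydroxyethyl group present) | CC[C@H](C)[C@@H]1[C@](C)(C(C)O)[C@H]2[C@H](C)C[C@@](C)(O)C[C@]2(O[Si]3(C(C)(C)C)C(C)(C)C)C(=O)[C@@]1(C)O3
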